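**Plan**

- Retrosynthesis (germacrane numbering: lactone C12–O–C6, ring fusion C6–C7, C13 the exocyclic CH2, C14 on C10, C15 on C4): the epoxide oxygen is taken off C1–C10 first, then the two acyl groups from O3 and O8 and C13 from C11. The lactone is moved from O6 back to O8, and the carbocycle is finally cut at C8–C9 while C1 is re-joined to C6.
- Enabling feature: the ten-membered carbocycle has a Z C4=C5 alkene between the oxygenated carbons C3 and C6, and the C6 oxygen is δ,ε to C1=C10 through C7–C8–C9. C1–C6 with C9, C10, C14 and C15 is therefore a latent 4-oxygenated 6-isopropenylcyclohexenone (the carvone carbon set). C7, C8(O), C11 and C12(=O) are a latent butenolide or furan. The two are tied together as an oxy-Cope retron.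
- Forward order: a carvone-derived cyclohexenone ring and a 2-silyloxyfuran ring are joined at C6–C7. One anionic [3,3] shift enlarges the six-membered ring to the ten-membered one and turns the furan into the cis-fused 8,12-lactone. Reduction at C6 and an acyl shift give the trans 6,12-lactone, then come C13, the two esters and last the oxirane ring.
- Stereochemistry: C3 comes from carvone (reduction, then Mitsunobu inversion). The carvone centre steers the furyl addition, and both centres are spent in a chair transition state that sets C8 and, through face-selective protonation, C7. C6 comes from outer-face hydride delivery, C1/C10 from peripheral peracid attack, the epoxy acid from a Sharpless epoxidation, and the 2-methylbutanoate from the bought (R)-acid.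

Key step: step 8

Remark: germacrane numbering is kept for every ten-membered-ring compound and α/β refer to the usual drawing with H-7 α; the target is then the 1β,10α-epoxy-3β,8β-diacyloxygermacra-4Z,11(13)-dien-12,6α-olide, absolute configuration 1R,3S,6R,7R,8R,10R.
Remark: the acyl groups are taken as drawn, i.e. (R)-2-methylbutanoyl on O3 and the cis-dimethyl (2S,3R)-2,3-dimethyloxirane-2-carbonyl group (epoxide of the tiglic series) on O8.

**Route**

Step 1
Reactants: 1 (R)-(−)-carvone
Product: 2 (1R,5R)-cis-carveol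
Conditions: NaBH4, CeCl3·7H2O, MeOH, 0 °C
Reagents that add atoms: none
Why: Luche 1,2-reduction of the enone; axial hydride delivery on the half-chair with the isopropenyl group equatorial should set C1 (R) cis to that group.

Step 2
Reactants: 2 (1R,5R)-cis-carveol
Product: 3 (1S,5R)-trans-carveyl 4-nitrobenzoate
Conditions: 4-O2NC6H4CO2H, PPh3, DIAD, THF, 0 °C → rt
Reagents that add atoms: 4-nitrobenzoic acid, O=C(O)c1ccc(cc1)[N+](=O)[O-]
Why: Mitsunobu esterification; SN2 displacement of the activated allylic alcohol inverts the carbinol centre to S, the configuration later required at C3.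

Step 3
Reactants: 3 (1S,5R)-trans-carveyl 4-nitrobenzoate
Product: 4 (1S,5R)-trans-carveol
Conditions: K2CO3, MeOH, rt
Reagents that add atoms: none
Why: Base-catalysed transesterification (methanolysis) cleaves the aryl ester at the acyl carbon, so the carbinol configuration is retained.

Step 4
Reactants: 4 (1S,5R)-trans-carveol
Product: 5 (1S,5R)-trans-carveol tert-butyldimethylsilyl ether
Conditions: TBSCl, imidazole, DMF, rt
Reagents that add atoms: tert-butyldimethylsilyl chloride, CC(C)(C)[Si](C)(C)Cl
Why: Standard imidazole-promoted silylation of a secondary allylic alcohol; the ether must survive KH, fluoride-buffered work-up, amide bases and acylations before its removal in step 17.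

Step 5
Reactants: 5 (1S,5R)-trans-carveol tert-butyldimethylsilyl ether
Product: 6 (4S,6R)-4-(tert-butyldimethylsilyloxy)-3-methyl-6-(prop-1-en-2-yl)cyclohex-2-en-1-one
Conditions: CrO3, 3,5-dimethylpyrazole, CH2Cl2, −20 °C
Reagents that add atoms: chromium trioxide, O=[Cr](=O)=O
Why: Allylic oxidation with the CrO3–3,5-dimethylpyrazole complex turns the only ring CH2 next to the alkene CH into the enone carbonyl; under these cold, non-basic conditions the isopropenyl group and the epimerisable centre beside the new carbonyl should stay untouched.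

Step 6
Reactants: 7 4-bromofuran-2(5H)-one
Product: 8 4-bromo-2-(triisopropylsilyloxy)furan
Conditions: TIPSOTf, Et3N, CH2Cl2, 0 °C
Reagents that add atoms: triisopropylsilyl trifluoromethanesulfonate, CC(C)[Si](C(C)C)(C(C)C)OS(=O)(=O)C(F)(F)F
Why: Soft enolisation and O-silylation of the butenolide (silyl dienol ether formation) aromatises the ring to the 2-silyloxyfuran and keeps the bromide for metalation.

Step 7
Reactants: 8 4-bromo-2-(triisopropylsilyloxy)furan; 6 (4S,6R)-4-(tert-butyldimethylsilyloxy)-3-methyl-6-(prop-1-en-2-yl)cyclohex-2-en-1-one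
Product: 11 (1R,4S,6R)-4-(tert-butyldimethylsilyloxy)-3-methyl-6-(prop-1-en-2-yl)-1-[5-(triisopropylsilyloxy)furan-3-yl]cyclohex-2-en-1-ol, via furyllithium 9 (not isolated), via furylcerium dichloride 10 (not isolated)
Conditions: 8, t-BuLi, Et2O, −78 °C; CeCl3, THF, −78 °C; 6, −78 °C; H2O/NaHCO3
Reagents that add atoms: none
Why: Bromine–lithium exchange, transmetalation to the less basic organocerium reagent (which suppresses enolisation of the doubly activated C–H beside the carbonyl) and 1,2-addition to the enone; equatorial attack anti to the neighbouring isopropenyl group should set the carbinol centre (1R) with furyl and isopropenyl trans.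

Step 8
Reactants: 11 (1R,4S,6R)-4-(tert-butyldimethylsilyloxy)-3-methyl-6-(prop-1-en-2-yl)-1-[5-(triisopropylsilyloxy)furan-3-yl]cyclohex-2-en-1-ol
Product: 15 (3S,7R,8R)-3-(tert-butyldimethylsilyloxy)-6-oxogermacra-1(10)E,4Z-dien-12,8-olide, via potassium alkoxide 12 (not isolated), via ring-expanded potassium dienolate 13 (not isolated), via silyl ketene acetal ketone 14 (not isolated)
Conditions: KH, 18-crown-6, THF, 0 °C → rt; AcOH, −78 °C; Bu4NF/AcOH, −78 → 0 °C
Reagents that add atoms: none
Why: Proposed new method: KH/18-crown-6 gives the naked alkoxide 12, in which the cyclohexene C1–C6 bond breaks while the isopropenyl CH2 (C9) bonds to furan C5 (C8) in a concerted anionic [3,3] shift with the furan C4=C5 bond as second alkene, dearomatising the furan to dienolate 13 (ketone enolate C6=C7 conjugated with the cyclic silyl ketene acetal), after which kinetic C-protonation at C7 (14) and buffered fluoride uncover ketone and lactone. The closest known reaction types are the anionic oxy-Cope ring expansion of 1-alkenyl-6-isopropenylcyclohex-2-enols to cyclodeca-2,6-dienones and anionic oxy-Cope shifts that consume a furan or benzofuran C=C bond; a 2-silyloxyfuran is new in this role, but it is only weakly aromatic and ends as an enolate plus a ketene acetal, which should pay for the dearomatisation. The ten-membered carbocycle is not closed end to end but arises by four-atom enlargement of the six-membered ring (C8–C9 made, C1–C6 broken), and the five-membered oxygen ring is carried over from the furan. C8 is fixed by the chair transition state with the ring bonds C1–C2 and C6–C5 equatorial, the alkoxide axial and the furan oxygen pseudo-equatorial, which translates the configurations at C1 and C6 of 11 into 8R and into a trans-cycloalkene enolate (C5 anti to C8) with one exposed face; protonation of C7 on that outer face (the inner one is covered by the C1=C10 half of the ring, and neither the enolate oxygen nor the fused ring can swing through the macrocycle) gives H-7 cis to H-8. The step needs the chair path, E geometry at C1=C10, retention of the Z C4=C5 bond and one face of the furan, all secured by the trans-diequatorial furyl and isopropenyl groups of 11 and by the ring-locked furan enol ether, which also holds the C8–O bond in the enolate plane (no β-elimination); the bulky triisopropylsilyl group is chosen to resist attack by the alkoxide.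

Step 9
Reactants: 15 (3S,7R,8R)-3-(tert-butyldimethylsilyloxy)-6-oxogermacra-1(10)E,4Z-dien-12,8-olide
Product: 16 3β-(tert-butyldimethylsilyloxy)-6α-hydroxygermacra-1(10)E,4Z-dien-12,8β-olide
Conditions: NaBH4, CeCl3·7H2O, MeOH/THF, −78 °C
Reagents that add atoms: none
Why: Luche 1,2-reduction of the Z-enone; the C6 carbonyl should keep the orientation left by the enolate (oxygen turned toward C8, C5 anti to C8) with its inner face covered by the ring, so hydride should add from outside and give the 6α-alcohol (6R) with H-6 anti to H-7.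

Step 10
Reactants: 16 3β-(tert-butyldimethylsilyloxy)-6α-hydroxygermacra-1(10)E,4Z-dien-12,8β-olide
Product: 17 3β-(tert-butyldimethylsilyloxy)-8β-hydroxygermacra-1(10)E,4Z-dien-12,6α-olide
Conditions: DBU (cat.), toluene, rt
Reagents that add atoms: none
Why: Base-catalysed translactonisation (intramolecular transesterification) in which O6 adds to C12 through a 2,6-dioxabicyclo[2.2.1]heptane-type tetrahedral intermediate reachable from the anti C5–C6–C7–C8, gauche C6–C7–C8–C9 ring conformer; the trans 6,12-lactone should be the thermodynamic isomer because the cis 8,12-lactone forces a small C6–C7–C8–C9 torsion on the ten-membered ring, and no stereocentre is touched.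

Step 11
Reactants: 17 3β-(tert-butyldimethylsilyloxy)-8β-hydroxygermacra-1(10)E,4Z-dien-12,6α-olide
Product: 19 13-(dimethylamino)-3β-(tert-butyldimethylsilyloxy)-8β-hydroxy-11,13-dihydrogermacra-1(10)E,4Z-dien-12,6α-olide, via dilithium alkoxide-enolate 18 (not isolated)
Conditions: LiN(iPr)2 (3 equiv), THF, −78 °C; Me2N=CH2 I, −78 → 0 °C; H2O
Reagents that add atoms: dimethyl(methylidene)ammonium iodide, C=[N+](C)C.[I-]
Why: Mannich aminomethylation of the lactone lithium enolate (formed after the alkoxide, hence the excess base) with the preformed iminium salt, which brings in C13; the new C11 centre is of no consequence because it becomes sp2 in step 12.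

Step 12
Reactants: 19 13-(dimethylamino)-3β-(tert-butyldimethylsilyloxy)-8β-hydroxy-11,13-dihydrogermacra-1(10)E,4Z-dien-12,6α-olide
Product: 21 3β-(tert-butyldimethylsilyloxy)-8β-hydroxygermacra-1(10)E,4Z,11(13)-trien-12,6α-olide, via trimethylammonium iodide 20 (not isolated)
Conditions: MeI, MeOH, rt; NaHCO3 (aq), CH2Cl2, rt
Reagents that add atoms: none
Why: Exhaustive N-methylation followed by base-induced β-elimination of trimethylamine (Hofmann-type, E1cB through the lactone enolate) gives the exocyclic α-methylene lactone.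

Step 13
Reactants: 22 tiglic acid
Product: 23 (E)-2-methylbut-2-en-1-ol
Conditions: LiAlH4, Et2O, 0 °C → rt
Reagents that add atoms: none
Why: Hydride reduction of the carboxylic acid with LiAlH4 gives the primary allylic alcohol and leaves the E alkene untouched.

Step 14
Reactants: 23 (E)-2-methylbut-2-en-1-ol
Product: 24 [(2R,3R)-2,3-dimethyloxiran-2-yl]methanol
Conditions: Ti(OiPr)4 (cat.), D-(−)-diethyl tartrate (cat.), t-BuOOH, 4 Å molecular sieves, CH2Cl2, −20 °C
Reagents that add atoms: tert-butyl hydroperoxide, CC(C)(C)OO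
Why: Sharpless asymmetric epoxidation of the E allylic alcohol; the D-(−)-tartrate catalyst delivers oxygen to the face that gives the (2R,3R) epoxy alcohol, setting both centres at once.

Step 15
Reactants: 24 [(2R,3R)-2,3-dimethyloxiran-2-yl]methanol
Product: 25 (2S,3R)-2,3-dimethyloxirane-2-carboxylic acid
Conditions: RuCl3·xH2O (cat.), NaIO4, MeCN/EtOAc/H2O, rt
Reagents that add atoms: sodium periodate, [Na+].[O-]I(=O)(=O)=O; water, O
Why: RuO4-catalysed oxidation of the primary alcohol to the acid (through the aldehyde hydrate) is a standard route to glycidic acids and leaves the oxirane intact; the C2 descriptor becomes S only through the change in priorities.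

Step 16
Reactants: 21 3β-(tert-butyldimethylsilyloxy)-8β-hydroxygermacra-1(10)E,4Z,11(13)-trien-12,6α-olide; 25 (2S,3R)-2,3-dimethyloxirane-2-carboxylic acid
Product: 27 3β-(tert-butyldimethylsilyloxy)-8β-[(2S,3R)-2,3-dimethyloxirane-2-carbonyloxy]germacra-1(10)E,4Z,11(13)-trien-12,6α-olide, via mixed anhydride 26 (not isolated)
Conditions: 25, 2,4,6-trichlorobenzoyl chloride, Et3N, toluene, rt; 21, DMAP, toluene, rt → 40 °C
Reagents that add atoms: none
Why: Yamaguchi esterification, in which DMAP attacks the mixed anhydride at the less hindered aliphatic carbonyl and the acylpyridinium acylates the secondary 8β-hydroxyl; the acid has no α-hydrogen, so its centres cannot epimerise.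

Step 17
Reactants: 27 3β-(tert-butyldimethylsilyloxy)-8β-[(2S,3R)-2,3-dimethyloxirane-2-carbonyloxy]germacra-1(10)E,4Z,11(13)-trien-12,6α-olide
Product: 28 3β-hydroxy-8β-[(2S,3R)-2,3-dimethyloxirane-2-carbonyloxy]germacra-1(10)E,4Z,11(13)-trien-12,6α-olide
Conditions: HF·pyridine, pyridine, THF, 0 °C → rt
Reagents that add atoms: none
Why: Fluoride-mediated cleavage of the allylic silyl ether with pyridine-buffered HF·pyridine, which should be mild enough for the α-methylene lactone, the glycidic ester and the lactone position.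

Step 18
Reactants: 28 3β-hydroxy-8β-[(2S,3R)-2,3-dimethyloxirane-2-carbonyloxy]germacra-1(10)E,4Z,11(13)-trien-12,6α-olide; 29 (R)-2-methylbutanoic acid
Product: 30 3β-[(2R)-2-methylbutanoyloxy]-8β-[(2S,3R)-2,3-dimethyloxirane-2-carbonyloxy]germacra-1(10)E,4Z,11(13)-trien-12,6α-olide
Conditions: EDC·HCl, DMAP (cat.), CH2Cl2, 0 °C → rt
Reagents that add atoms: none
Why: Steglich esterification (carbodiimide activation, DMAP acyl transfer) of the 3β-hydroxyl, run cold with catalytic DMAP so that the α-centre of the acid is not epimerised.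

Step 19
Reactants: 30 3β-[(2R)-2-methylbutanoyloxy]-8β-[(2S,3R)-2,3-dimethyloxirane-2-carbonyloxy]germacra-1(10)E,4Z,11(13)-trien-12,6α-olide
Product: 31 target CNP0265335.4
Conditions: mCPBA, NaHCO3, CH2Cl2, 0 °C
Reagents that add atoms: 3-chloroperoxybenzoic acid, O=C(OO)c1cccc(Cl)c1
Why: Prilezhaev epoxidation; only C1=C10 is electron-rich (C4=C5 carries two allylic acyloxy groups, C11=C13 is conjugated), and attack on its outer face in the ring conformer with C14 on the β face should give the 1β,10α-epoxide (1R,10R).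

**Compound list**

1 | (R)-(−)-carvone | C=C(C)[C@H]1CC(=O)C(C)=CC1 | starting material
2 | (1R,5R)-cis-carveol | C=C(C)[C@H]1C[C@@H](O)C(C)=CC1 | intermediate
3 | (1S,5R)-trans-carveyl 4-nitrobenzoate | C=C(C)[C@H]1C[C@H](OC(=O)c2ccc(cc2)[N+](=O)[O-])C(C)=CC1 | intermediate
4 | (1S,5R)-trans-carveol | C=C(C)[C@H]1C[C@H](O)C(C)=CC1 | intermediate
5 | (1S,5R)-trans-carveol tert-butyldimethylsilyl ether | C=C(C)[C@H]1C[C@H](O[Si](C)(C)C(C)(C)C)C(C)=CC1 | intermediate
6 | (4S,6R)-4-(tert-butyldimethylsilyloxy)-3-methyl-6-(prop-1-en-2-yl)cyclohex-2-en-1-one | C=C(C)[C@H]1C[C@H](O[Si](C)(C)C(C)(C)C)C(C)=CC1=O | intermediate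
7 | 4-bromofuran-2(5H)-one | O=C1C=C(Br)CO1 | starting material
8 | 4-bromo-2-(triisopropylsilyloxy)furan | CC(C)[Si](Oc1cc(Br)co1)(C(C)C)C(C)C | intermediate
9 | 4-lithio-2-(triisopropylsilyloxy)furan (not isolated) | CC(C)[Si](Oc1cc([Li])co1)(C(C)C)C(C)C | intermediate
10 | [5-(triisopropylsilyloxy)furan-3-yl]cerium dichloride (not isolated) | CC(C)[Si](Oc1cc([Ce](Cl)Cl)co1)(C(C)C)C(C)C | intermediate
11 | (1R,4S,6R)-4-(tert-butyldimethylsilyloxy)-3-methyl-6-(prop-1-en-2-yl)-1-[5-(triisopropylsilyloxy)furan-3-yl]cyclohex-2-en-1-ol | C=C(C)[C@H]1C[C@H](O[Si](C)(C)C(C)(C)C)C(C)=C[C@]1(O)c2coc(O[Si](C(C)C)(C(C)C)C(C)C)c2 | intermediate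
12 | potassium alkoxide of 11 (not isolated) | C=C(C)[C@H]1C[C@H](O[Si](C)(C)C(C)(C)C)C(C)=C[C@]1([O-])c2coc(O[Si](C(C)C)(C(C)C)C(C)C)c2.[K+] | intermediate
13 | ring-expanded potassium dienolate: ten-membered ring, enolate C6=C7 with C5 anti to C8, cyclic silyl ketene acetal C11=C12, 8R (not isolated) | CC(C)[Si](C(C)C)(C(C)C)OC1=C/C2=C(/[O-])\C=C(\C)[C@@H](O[Si](C)(C)C(C)(C)C)C/C=C(\C)C[C@H]2O1.[K+] | intermediate
14 | 6-keto silyl ketene acetal, 7α-H, 8α-H (not isolated) | CC(C)[Si](C(C)C)(C(C)C)OC1=C[C@H]2C(=O)/C=C(/C)[C@@H](O[Si](C)(C)C(C)(C)C)C/C=C(\C)C[C@H]2O1 | intermediate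
15 | (3S,7R,8R)-3-(tert-butyldimethylsilyloxy)-6-oxogermacra-1(10)E,4Z-dien-12,8-olide (3β-OSi, cis-fused 8β,12-lactone) | O=C1C[C@H]2C(=O)/C=C(/C)[C@@H](O[Si](C)(C)C(C)(C)C)C/C=C(\C)C[C@H]2O1 | intermediate
16 | 3β-(tert-butyldimethylsilyloxy)-6α-hydroxygermacra-1(10)E,4Z-dien-12,8β-olide | O=C1C[C@H]2[C@H](O)/C=C(/C)[C@@H](O[Si](C)(C)C(C)(C)C)C/C=C(\C)C[C@H]2O1 | intermediate
17 | 3β-(tert-butyldimethylsilyloxy)-8β-hydroxygermacra-1(10)E,4Z-dien-12,6α-olide (3S,6R,7R,8R; trans-fused lactone) | C1C(=O)O[C@@H]2/C=C(/C)[C@@H](O[Si](C)(C)C(C)(C)C)C/C=C(\C)C[C@@H](O)[C@@H]12 | intermediate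
18 | dilithium 8-alkoxide lactone enolate of 17 (not isolated) | C1=C([O-])O[C@@H]2/C=C(/C)[C@@H](O[Si](C)(C)C(C)(C)C)C/C=C(\C)C[C@@H]([O-])[C@@H]12.[Li+].[Li+] | intermediate
19 | 13-(dimethylamino)-11,13-dihydro derivative of 21 (C11 configuration left open, erased in step 12) | CN(C)CC1C(=O)O[C@@H]2/C=C(/C)[C@@H](O[Si](C)(C)C(C)(C)C)C/C=C(\C)C[C@@H](O)[C@@H]12 | intermediate
20 | 13-(trimethylammonio) iodide of 19 (not isolated) | C[N+](C)(C)CC1C(=O)O[C@@H]2/C=C(/C)[C@@H](O[Si](C)(C)C(C)(C)C)C/C=C(\C)C[C@@H](O)[C@@H]12.[I-] | intermediate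
21 | 3β-(tert-butyldimethylsilyloxy)-8β-hydroxygermacra-1(10)E,4Z,11(13)-trien-12,6α-olide | C=C1C(=O)O[C@@H]2/C=C(/C)[C@@H](O[Si](C)(C)C(C)(C)C)C/C=C(\C)C[C@@H](O)[C@@H]12 | intermediate
22 | tiglic acid, (E)-2-methylbut-2-enoic acid | C/C=C(\C)C(=O)O | starting material
23 | (E)-2-methylbut-2-en-1-ol | C/C=C(\C)CO | intermediate
24 | [(2R,3R)-2,3-dimethyloxiran-2-yl]methanol | OC[C@@]1(C)O[C@@H]1C | intermediate
25 | (2S,3R)-2,3-dimethyloxirane-2-carboxylic acid | OC(=O)[C@@]1(C)O[C@@H]1C | intermediate
26 | (2S,3R)-2,3-dimethyloxirane-2-carboxylic 2,4,6-trichlorobenzoic anhydride (not isolated) | O=C(OC(=O)[C@@]1(C)O[C@@H]1C)c2c(Cl)cc(Cl)cc2Cl | intermediate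
27 | 3β-(tert-butyldimethylsilyloxy)-8β-[(2S,3R)-2,3-dimethyloxirane-2-carbonyloxy]germacra-1(10)E,4Z,11(13)-trien-12,6α-olide | C=C1C(=O)O[C@@H]2/C=C(/C)[C@@H](O[Si](C)(C)C(C)(C)C)C/C=C(\C)C[C@@H](OC(=O)[C@@]3(C)O[C@@H]3C)[C@@H]12 | intermediate
28 | 3β-hydroxy-8β-[(2S,3R)-2,3-dimethyloxirane-2-carbonyloxy]germacra-1(10)E,4Z,11(13)-trien-12,6α-olide | C=C1C(=O)O[C@@H]2/C=C(/C)[C@@H](O)C/C=C(\C)C[C@@H](OC(=O)[C@@]3(C)O[C@@H]3C)[C@@H]12 | intermediate
29 | (R)-2-methylbutanoic acid | CC[C@@H](C)C(=O)O | starting material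
30 | 3β-[(2R)-2-methylbutanoyloxy]-8β-[(2S,3R)-2,3-dimethyloxirane-2-carbonyloxy]germacra-1(10)E,4Z,11(13)-trien-12,6α-olide | C=C1C(=O)O[C@@H]2/C=C(/C)[C@@H](OC(=O)[C@H](C)CC)C/C=C(\C)C[C@@H](OC(=O)[C@@]3(C)O[C@@H]3C)[C@@H]12 | intermediate
31 | CNP0265335.4, (1R,3S,6R,7R,8R,10R)-1β,10α-epoxy-3β-[(2R)-2-methylbutanoyloxy]-8β-[(2S,3R)-2,3-dimethyloxirane-2-carbonyloxy]germacra-4Z,11(13)-dien-12,6α-olide | C=C1C(=O)O[C@@H]2/C=C(/C)[C@@H](OC(=O)[C@H](C)CC)C[C@H]3O[C@]3(C)C[C@@H](OC(=O)[C@@]3(C)O[C@@H]3C)[C@@H]12 | target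

**Count**

Total steps: 19. Longest linear sequence: 15 steps (steps 1–5, 7–12 and 16–19, from carvone).

**Steps most likely to fail**

1. Step 8. Silyl transfer from the silyloxyfuran to the naked alkoxide (or its desilylation) may outrun the sigmatropic shift, or the dearomatising shift may need temperatures the silyl ketene acetal does not tolerate. After the shift, β-elimination of O8 or epimerisation at C7 during the fluoride stage are further hazards.
   Fallback, known reaction types only, with the ring expansion kept and the oxidation level of C12 adjusted afterwards: bought 3-bromofuran is lithiated with t-BuLi to 3-furyllithium F1, passed to CeCl3 to give 3-furylcerium dichloride F2, and added to enone 6 to give the 3-furyl carbinol F3. KH/18-crown-6 forms its potassium alkoxide F4, which should undergo the documented anionic oxy-Cope shift across a plain furan C2=C3 bond, here combined with the equally documented cyclohexenol-to-cyclodecenone enlargement. This gives the potassium dienolate F5 and, after cold AcOH, the cis-fused 2,3-dihydrofuran ketone F6 (enol ether C11=C12). Hydration of the enol ether with PPTS in wet THF gives the lactol F7, and oxidation with TEMPO/PhI(OAc)2 gives the lactone. The sequence sets out from 6 and returns at 15.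

2. Step 10. The acyl-transfer equilibrium may rest on the side of the cis 8,12-lactone, or stop at a mixture of the two lactones.
   Fallback, making the transfer stepwise and irreversible: from 16, Et3SiCl/imidazole gives the 6-O-triethylsilyl ether F8. Me3Al with MeNH(OMe)·HCl opens the lactone to the N-methoxy-N-methylamide F9 with O8 free. Yamaguchi acylation with 25 (through 26) gives the 8-O-epoxyacyl amide F10. PPTS in MeOH removes only the triethylsilyl group to give the 6-hydroxy amide F11, whose O6 closes on the amide under the same mild acid to the 6,12-lactone F12, the 11,13-dihydro analogue of 27. Its lithium enolate F13 (LiN(SiMe3)2, THF, −78 °C) is aminomethylated with Me2N=CH2 I to the Mannich base F14. Methylation to the ammonium iodide F15 and NaHCO3 elimination then give 27. The sequence sets out from 16 and returns at 27, bypassing the free 8-hydroxy lactones.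

3. Step 9. Facial selectivity at C6 may be poor if the carbonyl group can turn through the ring, so that hydride also arrives from the other face.
   Fallback, correcting the centre by substitution and not by reduction: the 6β-alcohol F16 obtained from 15 is esterified under Mitsunobu conditions (4-nitrobenzoic acid, PPh3, DIAD) with inversion to the 6α-(4-nitrobenzoate) F17. Methanolysis (K2CO3, MeOH, 0 °C) then frees the 6α-hydroxyl. The sequence sets out from 15 and returns at 16.

**Further compounds**

F1 | step 8 | 3-furyllithium | [Li]c1ccoc1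
F2 | step 8 | 3-furylcerium dichloride | Cl[Ce](Cl)c1ccoc1
F3 | step 8 | (1R,4S,6R)-4-(tert-butyldimethylsilyloxy)-1-(furan-3-yl)-3-methyl-6-(prop-1-en-2-yl)cyclohex-2-en-1-ol | C=C(C)[C@H]1C[C@H](O[Si](C)(C)C(C)(C)C)C(C)=C[C@]1(O)c2ccoc2
F4 | step 8 | potassium alkoxide of F3 | C=C(C)[C@H]1C[C@H](O[Si](C)(C)C(C)(C)C)C(C)=C[C@]1([O-])c2ccoc2.[K+]
F5 | step 8 | ring-expanded potassium dienolate with 2,3-dihydrofuran ring | C1=C/C2=C(/[O-])\C=C(\C)[C@@H](O[Si](C)(C)C(C)(C)C)C/C=C(\C)C[C@H]2O1.[K+]
F6 | step 8 | 3β-(tert-butyldimethylsilyloxy)-6-oxo-8β,12-epoxygermacra-1(10)E,4Z,11-triene (cis-fused 2,3-dihydrofuran) | C1=C[C@H]2C(=O)/C=C(/C)[C@@H](O[Si](C)(C)C(C)(C)C)C/C=C(\C)C[C@H]2O1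
F7 | step 8 | 12-hydroxy lactol of F6 (anomers) | OC1C[C@H]2C(=O)/C=C(/C)[C@@H](O[Si](C)(C)C(C)(C)C)C/C=C(\C)C[C@H]2O1
F8 | step 10 | 6-O-triethylsilyl ether of 16 | O=C1C[C@H]2[C@H](O[Si](CC)(CC)CC)/C=C(/C)[C@@H](O[Si](C)(C)C(C)(C)C)C/C=C(\C)C[C@H]2O1
F9 | step 10 | 8β-hydroxy N-methoxy-N-methylamide (ring-opened F8) | CON(C)C(=O)C[C@H]1[C@H](O[Si](CC)(CC)CC)/C=C(/C)[C@@H](O[Si](C)(C)C(C)(C)C)C/C=C(\C)C[C@H]1O
F10 | step 10 | 8β-[(2S,3R)-2,3-dimethyloxirane-2-carbonyloxy] amide | CON(C)C(=O)C[C@H]1[C@H](O[Si](CC)(CC)CC)/C=C(/C)[C@@H](O[Si](C)(C)C(C)(C)C)C/C=C(\C)C[C@H]1OC(=O)[C@@]2(C)O[C@@H]2C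
F11 | step 10 | 6α-hydroxy amide (F10 without the triethylsilyl group) | CON(C)C(=O)C[C@H]1[C@H](O)/C=C(/C)[C@@H](O[Si](C)(C)C(C)(C)C)C/C=C(\C)C[C@H]1OC(=O)[C@@]2(C)O[C@@H]2C
F12 | step 10 | 11,13-dihydro analogue of 27 | C1C(=O)O[C@@H]2/C=C(/C)[C@@H](O[Si](C)(C)C(C)(C)C)C/C=C(\C)C[C@@H](OC(=O)[C@@]3(C)O[C@@H]3C)[C@@H]12
F13 | step 10 | lithium enolate of F12 | C1=C([O-])O[C@@H]2/C=C(/C)[C@@H](O[Si](C)(C)C(C)(C)C)C/C=C(\C)C[C@@H](OC(=O)[C@@]3(C)O[C@@H]3C)[C@@H]12.[Li+]
F14 | step 10 | 13-(dimethylamino) Mannich base of F12 | CN(C)CC1C(=O)O[C@@H]2/C=C(/C)[C@@H](O[Si](C)(C)C(C)(C)C)C/C=C(\C)C[C@@H](OC(=O)[C@@]3(C)O[C@@H]3C)[C@@H]12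
F15 | step 10 | 13-(trimethylammonio) iodide of F14 | C[N+](C)(C)CC1C(=O)O[C@@H]2/C=C(/C)[C@@H](O[Si](C)(C)C(C)(C)C)C/C=C(\C)C[C@@H](OC(=O)[C@@]3(C)O[C@@H]3C)[C@@H]12.[I-]
F16 | step 9 | 6β-hydroxy epimer of 16 | O=C1C[C@H]2[C@@H](O)/C=C(/C)[C@@H](O[Si](C)(C)C(C)(C)C)C/C=C(\C)C[C@H]2O1
F17 | step 9 | 6α-(4-nitrobenzoyloxy) ester of 16 | O=C1C[C@H]2[C@H](OC(=O)c3ccc(cc3)[N+](=O)[O-])/C=C(/C)[C@@H](O[Si](C)(C)C(C)(C)C)C/C=C(\C)C[C@H]2O1
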